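**Retrosynthetic overview**

- Ring A (the 3,4-dimethoxyphenyl ring, C1–C6) carries H, OMe, OMe, H on C2, C3, C4, C5, a locally symmetric four-carbon edge. Cutting C1–C2 and C5–C6 gives 2,3-dimethoxybuta-1,3-diene and a terminal alkyne C1≡C6 on C7; the forward reaction is a cobalt-catalysed [4+2] cycloaddition followed by dehydrogenation.
- The alkyne diacetate 18 comes from the trans lactone 16 by reduction and acetylation. The C7–C8 bond is made by alkylating the enolate of (R)-lactone 13 with propargyl bromide anti to the C8' substituent, which sets C8.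
- Lactone 13 comes from an Evans alkylation of a succinate imide with the ring B benzylic bromide (C7'–C8' bond, sets C8'). Only enolate and hydride chemistry meets the alkyne before the key step, so no radical or low-valent metal step has to tolerate it.
- Ring order: ring B is bought; a temporary lactone ring is closed in step 6 and opened in step 8; ring A is closed in step 10 and aromatised in step 11; debenzylation ends the route.

Key step: step 10

Assumption: lignan numbering is used (ring A on C7/C8/C9, ring B on C7'/C8'/C9'), and 4-(benzyloxy)-3,5-dimethoxybenzaldehyde is taken as purchasable (otherwise one benzylation of syringaldehyde precedes step 1).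

**Route**

Step 1
Reactants: 1 4-(benzyloxy)-3,5-dimethoxybenzaldehyde
Product: 2 [4-(benzyloxy)-3,5-dimethoxyphenyl]methanol
Conditions: NaBH4, MeOH/THF, 0 °C
Reagents that add atoms: none
Why: Borohydride reduction of an aryl aldehyde to the benzylic alcohol, with no other reducible group present.

Step 2
Reactants: 2 [4-(benzyloxy)-3,5-dimethoxyphenyl]methanol
Product: 3 2-(benzyloxy)-5-(bromomethyl)-1,3-dimethoxybenzene
Conditions: PBr3 (0.4 equiv), CH2Cl2, 0 °C
Reagents that add atoms: phosphorus tribromide, BrP(Br)Br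
Why: Bromination of an electron-rich benzylic alcohol through its phosphite ester, under which the aryl benzyl ether and the methyl ethers are inert.

Step 3
Reactants: 4 4-tert-butoxy-4-oxobutanoic acid (mono-tert-butyl succinate); 5 pivaloyl chloride; 6 (4R)-4-benzyl-1,3-oxazolidin-2-one
Product: 8 tert-butyl 4-[(4R)-4-benzyl-2-oxo-1,3-oxazolidin-3-yl]-4-oxobutanoate, via pivalic mixed anhydride 7 (not isolated)
Conditions: Et3N, THF, −20 °C (4 + 5); then 6, LiCl, −20 °C to rt
Reagents that add atoms: none
Why: N-acylation of the oxazolidinone through the mixed pivalic anhydride, whose unhindered succinyl carbonyl is the one attacked.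

Step 4
Reactants: 8 tert-butyl 4-[(4R)-4-benzyl-2-oxo-1,3-oxazolidin-3-yl]-4-oxobutanoate; 3 2-(benzyloxy)-5-(bromomethyl)-1,3-dimethoxybenzene
Product: 10 tert-butyl (3R)-3-[4-(benzyloxy)-3,5-dimethoxybenzyl]-4-[(4R)-4-benzyl-2-oxo-1,3-oxazolidin-3-yl]-4-oxobutanoate, via sodium Z-enolate 9 (not isolated)
Conditions: NaHMDS (1.05 equiv), THF, −78 °C; then 3, −78 to −20 °C
Reagents that add atoms: none
Why: Evans asymmetric alkylation, in which the more acidic imide α-CH2 gives the chelated Z-enolate and the benzylic bromide enters on the face opposite the C4 benzyl group of the (R)-auxiliary, setting C8' as (R).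

Step 5
Reactants: 10 tert-butyl (3R)-3-[4-(benzyloxy)-3,5-dimethoxybenzyl]-4-[(4R)-4-benzyl-2-oxo-1,3-oxazolidin-3-yl]-4-oxobutanoate
Product: 11 tert-butyl (3R)-3-[4-(benzyloxy)-3,5-dimethoxybenzyl]-4-hydroxybutanoate
Conditions: LiBH4, MeOH (1 equiv), THF, 0 °C
Reagents that add atoms: none
Why: Reductive removal of the oxazolidinone with LiBH4, which reduces the exocyclic imide carbonyl faster than the hindered tert-butyl ester and does not enolise the stereocentre.

Step 6
Reactants: 11 tert-butyl (3R)-3-[4-(benzyloxy)-3,5-dimethoxybenzyl]-4-hydroxybutanoate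
Product: 13 (4R)-4-[4-(benzyloxy)-3,5-dimethoxybenzyl]oxolan-2-one, via hydroxy acid 12 (not isolated)
Conditions: TsOH·H2O (10 mol%), PhMe, 80 °C
Reagents that add atoms: none
Why: Acid-catalysed loss of isobutene from the tert-butyl ester and lactonisation of the γ-hydroxy acid to the five-membered lactone, with the stereocentre not involved and the benzyl ether stable to catalytic acid.

Step 7
Reactants: 13 (4R)-4-[4-(benzyloxy)-3,5-dimethoxybenzyl]oxolan-2-one; 14 3-bromoprop-1-yne (propargyl bromide)
Product: 16 (3R,4R)-4-[4-(benzyloxy)-3,5-dimethoxybenzyl]-3-(prop-2-yn-1-yl)oxolan-2-one, via lithium enolate 15 (not isolated)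
Conditions: LiHMDS (1.1 equiv), THF, −78 °C; then 14, DMPU, −78 to −40 °C
Reagents that add atoms: none
Why: Alkylation of the lactone enolate, where the electrophile approaches anti to the β-arylmethyl group as in classical trans-dibenzylbutyrolactone lignan chemistry, setting C8 as (R) in the trans lactone.

Step 8
Reactants: 16 (3R,4R)-4-[4-(benzyloxy)-3,5-dimethoxybenzyl]-3-(prop-2-yn-1-yl)oxolan-2-one
Product: 17 (2R,3R)-2-[4-(benzyloxy)-3,5-dimethoxybenzyl]-3-(prop-2-yn-1-yl)butane-1,4-diol
Conditions: LiAlH4, THF, 0 °C to rt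
Reagents that add atoms: none
Why: Hydride reduction of the lactone to the 1,4-diol, which leaves the isolated terminal alkyne, the benzyl ether and both stereocentres untouched at this temperature.

Step 9
Reactants: 17 (2R,3R)-2-[4-(benzyloxy)-3,5-dimethoxybenzyl]-3-(prop-2-yn-1-yl)butane-1,4-diol
Product: 18 (2R,3R)-2-[4-(benzyloxy)-3,5-dimethoxybenzyl]-3-(prop-2-yn-1-yl)butane-1,4-diyl diacetate
Conditions: Ac2O, pyridine, DMAP (cat.), CH2Cl2, rt
Reagents that add atoms: acetic anhydride, CC(=O)OC(C)=O
Why: DMAP-catalysed acetylation of the two primary alcohols, which installs the C9 and C9' acetates of the target before any acid-labile group exists.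

Step 10
Reactants: 18 (2R,3R)-2-[4-(benzyloxy)-3,5-dimethoxybenzyl]-3-(prop-2-yn-1-yl)butane-1,4-diyl diacetate; 19 2,3-dimethoxybuta-1,3-diene
Product: 20 (2R,3R)-2-[4-(benzyloxy)-3,5-dimethoxybenzyl]-3-[(4,5-dimethoxycyclohexa-1,4-dien-1-yl)methyl]butane-1,4-diyl diacetate
Conditions: CoBr2(dppe) (10 mol%; dppe = 1,2-bis(diphenylphosphino)ethane), Zn dust (20 mol%), ZnI2 (20 mol%), 19 (3 equiv), dry CH2Cl2, rt, slow addition of 18; filtration through basic alumina
Reagents that add atoms: none
Why: Zinc reduces CoBr2(dppe) to a monovalent cobalt species and ZnI2 removes halide, so diene 19 and the terminal alkyne of 18 bind at one metal centre; oxidative cyclisation joins a diene terminus to an alkyne carbon and reductive elimination from the allyl–vinyl cobaltacycle forms the second bond. The closest known reaction type is the cobalt-catalysed neutral Diels–Alder reaction of unactivated terminal alkynes with 2,3-dialkyl and oxygen-substituted 1,3-dienes, of which this 2,3-dimethoxy diene is a close but untested member. Ring A is closed as its 1,4-dihydro form in a formal intermolecular [4+2] mode, with the C1–C2 and C5–C6 bonds made in one catalytic cycle. No stereocentre is created, and C8 and C8' sit away from the reacting alkyne and are not enolisable under these neutral conditions. The step needs chemoselectivity for cross-cycloaddition over alkyne cyclotrimerisation and survival of the acid-labile enol ethers, which excess diene, slow alkyne addition, dry non-coordinating solvent at room temperature and a basic work-up should secure; the diene is symmetric, so there is no regiochemical question.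

Step 11
Reactants: 20 (2R,3R)-2-[4-(benzyloxy)-3,5-dimethoxybenzyl]-3-[(4,5-dimethoxycyclohexa-1,4-dien-1-yl)methyl]butane-1,4-diyl diacetate
Product: 21 (2R,3R)-2-[4-(benzyloxy)-3,5-dimethoxybenzyl]-3-(3,4-dimethoxybenzyl)butane-1,4-diyl diacetate (O-benzyl Justin C)
Conditions: DDQ (1.05 equiv), NaHCO3 (solid), CH2Cl2, 0 °C
Reagents that add atoms: none
Why: DDQ dehydrogenation of a cyclohexa-1,4-diene (hydride abstraction from a doubly allylic CH2, then proton loss) is driven by aromatisation and is fast at 0 °C, so one equivalent should spare the benzylic positions and the benzyl ether while the bicarbonate keeps the enol ethers from hydrolysing.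

Step 12
Reactants: 21 (2R,3R)-2-[4-(benzyloxy)-3,5-dimethoxybenzyl]-3-(3,4-dimethoxybenzyl)butane-1,4-diyl diacetate
Product: 22 Justin C, (2R,3R)-2-(3,4-dimethoxybenzyl)-3-(4-hydroxy-3,5-dimethoxybenzyl)butane-1,4-diyl diacetate
Conditions: H2 (1 atm), 10% Pd/C, EtOAc, rt
Reagents that add atoms: none
Why: Hydrogenolysis of the aryl benzyl ether over palladium on carbon frees the ring B phenol under neutral conditions that leave the acetates, the methyl ethers and both stereocentres unchanged.

**Compound list**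

1 | 4-(benzyloxy)-3,5-dimethoxybenzaldehyde | COc1cc(C=O)cc(OC)c1OCc1ccccc1 | starting material
2 | [4-(benzyloxy)-3,5-dimethoxyphenyl]methanol | COc1cc(CO)cc(OC)c1OCc1ccccc1 | intermediate
3 | 2-(benzyloxy)-5-(bromomethyl)-1,3-dimethoxybenzene | COc1cc(CBr)cc(OC)c1OCc1ccccc1 | intermediate
4 | 4-tert-butoxy-4-oxobutanoic acid | CC(C)(C)OC(=O)CCC(=O)O | starting material
5 | pivaloyl chloride | CC(C)(C)C(=O)Cl | starting material
6 | (4R)-4-benzyl-1,3-oxazolidin-2-one | O=C1N[C@H](Cc2ccccc2)CO1 | starting material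
7 | 4-tert-butoxy-4-oxobutanoic pivalic anhydride | CC(C)(C)OC(=O)CCC(=O)OC(=O)C(C)(C)C | intermediate
8 | tert-butyl 4-[(4R)-4-benzyl-2-oxo-1,3-oxazolidin-3-yl]-4-oxobutanoate | CC(C)(C)OC(=O)CCC(=O)N1[C@H](Cc2ccccc2)COC1=O | intermediate
9 | sodium (1Z)-1-[(4R)-4-benzyl-2-oxo-1,3-oxazolidin-3-yl]-4-tert-butoxy-4-oxobut-1-en-1-olate | CC(C)(C)OC(=O)C/C=C(\[O-])N1[C@H](Cc2ccccc2)COC1=O.[Na+] | intermediate
10 | tert-butyl (3R)-3-[4-(benzyloxy)-3,5-dimethoxybenzyl]-4-[(4R)-4-benzyl-2-oxo-1,3-oxazolidin-3-yl]-4-oxobutanoate | CC(C)(C)OC(=O)C[C@@H](Cc1cc(OC)c(OCc2ccccc2)c(OC)c1)C(=O)N1[C@H](Cc2ccccc2)COC1=O | intermediate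
11 | tert-butyl (3R)-3-[4-(benzyloxy)-3,5-dimethoxybenzyl]-4-hydroxybutanoate | CC(C)(C)OC(=O)C[C@@H](Cc1cc(OC)c(OCc2ccccc2)c(OC)c1)CO | intermediate
12 | (3R)-3-[4-(benzyloxy)-3,5-dimethoxybenzyl]-4-hydroxybutanoic acid | OC(=O)C[C@@H](Cc1cc(OC)c(OCc2ccccc2)c(OC)c1)CO | intermediate
13 | (4R)-4-[4-(benzyloxy)-3,5-dimethoxybenzyl]oxolan-2-one | O=C1C[C@@H](Cc2cc(OC)c(OCc3ccccc3)c(OC)c2)CO1 | intermediate
14 | 3-bromoprop-1-yne | C#CCBr | starting material
15 | lithium (4R)-4-[4-(benzyloxy)-3,5-dimethoxybenzyl]-4,5-dihydrofuran-2-olate | [Li+].[O-]C1=C[C@@H](Cc2cc(OC)c(OCc3ccccc3)c(OC)c2)CO1 | intermediate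
16 | (3R,4R)-4-[4-(benzyloxy)-3,5-dimethoxybenzyl]-3-(prop-2-yn-1-yl)oxolan-2-one | O=C1[C@H](CC#C)[C@@H](Cc2cc(OC)c(OCc3ccccc3)c(OC)c2)CO1 | intermediate
17 | (2R,3R)-2-[4-(benzyloxy)-3,5-dimethoxybenzyl]-3-(prop-2-yn-1-yl)butane-1,4-diol | C#CC[C@@H](CO)[C@H](CO)Cc1cc(OC)c(OCc2ccccc2)c(OC)c1 | intermediate
18 | (2R,3R)-2-[4-(benzyloxy)-3,5-dimethoxybenzyl]-3-(prop-2-yn-1-yl)butane-1,4-diyl diacetate | C#CC[C@@H](COC(C)=O)[C@H](COC(C)=O)Cc1cc(OC)c(OCc2ccccc2)c(OC)c1 | intermediate
19 | 2,3-dimethoxybuta-1,3-diene | C=C(OC)C(=C)OC | starting material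
20 | (2R,3R)-2-[4-(benzyloxy)-3,5-dimethoxybenzyl]-3-[(4,5-dimethoxycyclohexa-1,4-dien-1-yl)methyl]butane-1,4-diyl diacetate | COC1=C(OC)CC(C[C@@H](COC(C)=O)[C@H](COC(C)=O)Cc2cc(OC)c(OCc3ccccc3)c(OC)c2)=CC1 | intermediate
21 | (2R,3R)-2-[4-(benzyloxy)-3,5-dimethoxybenzyl]-3-(3,4-dimethoxybenzyl)butane-1,4-diyl diacetate | COc1ccc(C[C@@H](COC(C)=O)[C@H](COC(C)=O)Cc2cc(OC)c(OCc3ccccc3)c(OC)c2)cc1OC | intermediate
22 | Justin C, (2R,3R)-2-(3,4-dimethoxybenzyl)-3-(4-hydroxy-3,5-dimethoxybenzyl)butane-1,4-diyl diacetate | COc1ccc(C[C@@H](COC(C)=O)[C@H](COC(C)=O)Cc2cc(OC)c(O)c(OC)c2)cc1OC | target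

**Step count**

Total step count: 12.
Longest linear sequence: 11 steps (from 1 through steps 1, 2 and 4 to 12; step 3 is the one-step side branch).

**Steps most likely to fail**

Step 10. Alkyne cyclotrimerisation may outrun the cross-cycloaddition, the electron-rich dialkoxy diene may oligomerise or hydrolyse under the zinc Lewis acid, and catalyst turnover with this diene may be low. The fallback builds ring A by classical benzylation instead. It sets out from lactone 13: LiHMDS in THF at −78 °C followed by 4-(bromomethyl)-1,2-dimethoxybenzene should give, by the same anti alkylation, (3R,4R)-4-[4-(benzyloxy)-3,5-dimethoxybenzyl]-3-(3,4-dimethoxybenzyl)oxolan-2-one F1. LiAlH4 in THF then gives (2R,3R)-2-[4-(benzyloxy)-3,5-dimethoxybenzyl]-3-(3,4-dimethoxybenzyl)butane-1,4-diol F2. Acetylation with Ac2O and pyridine comes back to the route at compound 21.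

Step 11. Over-oxidation at the benzylic positions of the two electron-rich rings, or acid-promoted hydrolysis of the bis-enol ether before dehydrogenation, may erode the material. The fallback replaces the quinone oxidant by catalytic transfer dehydrogenation. It sets out from 20, which is stirred with 10% Pd/C in EtOAc under argon at rt to 40 °C. The cyclohexa-1,4-diene then acts as a built-in hydrogen donor, as cyclohexa-1,4-diene does in palladium-catalysed transfer hydrogenolysis of benzyl ethers, so ring A aromatises while the released hydrogen cleaves the benzyl ether. Any benzyl ether left is removed by admitting H2 once the diene is consumed. The fallback comes back at compound 22 and makes no compound outside the list (F0).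

Step 7. Proton transfer from the acetylenic C–H of the electrophile or of the product to the enolate may stall conversion and lead to double alkylation, and the small electrophile may erode the trans selectivity. The fallback masks the alkyne terminus. It sets out from 13: LiHMDS in THF at −78 °C followed by 3-bromo-1-(trimethylsilyl)prop-1-yne should give (3R,4R)-4-[4-(benzyloxy)-3,5-dimethoxybenzyl]-3-[3-(trimethylsilyl)prop-2-yn-1-yl]oxolan-2-one F3. LiAlH4 then gives (2R,3R)-2-[4-(benzyloxy)-3,5-dimethoxybenzyl]-3-[3-(trimethylsilyl)prop-2-yn-1-yl]butane-1,4-diol F4. K2CO3 in MeOH removes the silyl group and comes back to the route at compound 17.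

Further compounds
F1 | step 10 | (3R,4R)-4-[4-(benzyloxy)-3,5-dimethoxybenzyl]-3-(3,4-dimethoxybenzyl)oxolan-2-one | O=C1[C@H](Cc2ccc(OC)c(OC)c2)[C@@H](Cc2cc(OC)c(OCc3ccccc3)c(OC)c2)CO1
F2 | step 10 | (2R,3R)-2-[4-(benzyloxy)-3,5-dimethoxybenzyl]-3-(3,4-dimethoxybenzyl)butane-1,4-diol | COc1ccc(C[C@@H](CO)[C@H](CO)Cc2cc(OC)c(OCc3ccccc3)c(OC)c2)cc1OC
F0 | step 11 | none | none
F3 | step 7 | (3R,4R)-4-[4-(benzyloxy)-3,5-dimethoxybenzyl]-3-[3-(trimethylsilyl)prop-2-yn-1-yl]oxolan-2-one | O=C1[C@H](CC#C[Si](C)(C)C)[C@@H](Cc2cc(OC)c(OCc3ccccc3)c(OC)c2)CO1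
F4 | step 7 | (2R,3R)-2-[4-(benzyloxy)-3,5-dimethoxybenzyl]-3-[3-(trimethylsilyl)prop-2-yn-1-yl]butane-1,4-diol | C[Si](C)(C)C#CC[C@@H](CO)[C@H](CO)Cc1cc(OC)c(OCc2ccccc2)c(OC)c1
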